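**Remarks on the chemistry (assumptions)**

- Gibberellane numbering is used for every intermediate; β is the face of ring B that carries H-5, H-9, C15 and the C7 ester, and α is the face that carries C19, C20 and ring C.
- The sense of induction in step 2 is assumed to follow the accepted model for oxazaborolidinium catalysts; the catalyst enantiomer written is the one taken to give (R) at C4, and its antipode would be used otherwise.
- The target 29 is drawn as the open keto aldehyde; a lactol between C19 and C20 may be in equilibrium with it.

## Analysis of the target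

Compound 29 is a C20 gibberellin 7,19-diacid. A trans-fused hydrindane (ring A: C1–C5 and C10; ring B: C5, C6, C8, C9, C10) carries on C8 and C9 a bicyclo[3.2.1]octane built from ring C (C8, C9, C11–C14) and ring D (C8, C13–C16), with a methylene on C16 and a ketone at C12. Seven stereocentres are present (C4, C5, C6, C8, C9, C10, C13), three of them quaternary (C4, C8, C10); C13 is a bridgehead that follows from C8, so six need control. C19 and C20 are cis on the α face of ring A, ring C is fused to the α face of ring B, and H-5, H-9, the C7 carboxyl and the C15–C16 bridge are β. The sensitive groups are a neopentyl aldehyde placed 1,5 to a ketone, an exocyclic alkene beside a bridgehead and an epimerisable C6 between two hindered carbons. The difficulty lies in the congested run C4–C5–C10–C9–C8 and in bringing a one-carbon unit at the aldehyde level onto quaternary C10. The strategy rests on the 1,5 relation of the formyl carbon C20 and the ketone carbon C12 through C10–C9–C11: C10–C20 and C9–C11 are the two bonds that a [2+2] photocycloaddition of a C9=C10 alkene with the C11=C20 bond of an acylated β-keto aldehyde enol forms, and cleavage of C11–C20 in the derived cyclobutanol then releases the keto aldehyde.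

## Retrosynthetic reasoning

**29 to 28.** Both acids travel as methyl esters to the end, so the last disconnection cuts only two O–CH3 bonds. The forward step has to free the two hindered carboxyl groups of 28 without touching the aldehyde, the ketone or C6.

**28 to 26 (through 27).** The C20 aldehyde and the C11 methylene of 28 are rejoined as a C11–C20 bond, which gives the cyclobutanol 27 and its pivalate 26. The forward reaction is an ester cleavage followed by a strain-driven retro-aldol. Keeping the aldehyde locked in the four-membered ring until then also makes C11 a cyclobutane methine, so the C12 ketone can be enolised only towards C13.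

**26 to 24 (through 25).** Ring D is opened at C13–C16. The forward step is a 5-exo-dig addition of the C12=C13 silyl enol ether 25 to the metal-activated propargyl group on C8. It forms the bridged bicycle, the C13 bridgehead and the 16-methylene together, and it needs the alkyne to sit axial on ring C.

**24 to 23.** This is the key disconnection: C9–C11 and C10–C20 are cut together. It reveals the E-configured β-pivaloyloxy enone and the C9=C10 alkene of the ring A/B hydrindene 23. Cutting here is better than cutting ring C elsewhere because the forward photocycloaddition builds ring C, makes quaternary C10 and delivers C20 at the aldehyde oxidation level in one step, with the face set by the tether at C8.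

**23 to 20 (through 21).** The enol ester is cut at the O–acyl bond (acyl donor 22) and then at C11–C20. The forward sequence is a kinetic formylation of the methyl ketone 20 on its methyl group, then O-acylation of 21 on the formyl oxygen.

**20 to 16 (through 19, 18 and 17).** The C9=C10 alkene is traced back to a C9 ketone conjugated with a C1(10) alkene. Reduction of the tosylhydrazone 18 moves the double bond from C1(10) to C9(10) and removes the oxygen, and the mechanism allows no other regiochemistry. The side-chain ketone has to be masked as the ketal (17, 19) while this is done.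

**16 to 11 (through 14 and 13).** The two bonds from C8 to C15 and C14 are cut. With C10 held as sp2 by the enone, the C9 ketone of 11 can only be enolised kinetically towards C8. Propargyl bromide 12 goes in first (13). The 3-oxobutyl chain from 15 goes in second, through the silyl dienol ether 14, because the second group enters anti to the 6β-ester and the chain must be α.

**11 to 8 (through 10 and 9).** Ring B is cut at C9–C10. The forward step is an intramolecular acylation of the ring A alkene by the acid chloride 9, followed by base-induced elimination from the chloro ketone 10 to the conjugated enone. The base also corrects C6, which is epimerisable and prefers the ester trans to C4.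

**8 to 3 and 4 (through 7, 6 and 5).** Ring A is cut at C4–C5 and C2–C3. An endo, "ortho" Diels–Alder reaction of methacrolein 4 with the 1-substituted diene 3 under a chiral Lewis acid sets the quaternary C4 and C5 in one step, with the formyl group (later C19) cis to the C6 chain. Oxidation, esterification and tert-butyl ester cleavage then give 8.

**3 to 1 and 2.** The C6–C8 bond is cut. Deconjugative α-alkylation of methyl sorbate 1 with tert-butyl bromoacetate 2 gives the diene and a differentiated succinate in one operation.

## Alternatives that were turned down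

Alternative 1: Rings A and B are disconnected together at C5–C10 and C3–C4. In the forward direction, heating joins a C10=C1–C2=C3 diene to a Z-configured C4=C5 methyl enoate held by the C9–C8–C6 chain and gives the ring A/B/C adduct A1.
- For: two rings and three stereocentres (C4, C5, C10) form in one thermal step, and C20 is present on the diene from the start. On convergence and on the number of bonds made in the key step this alternative is stronger than the chosen route.
- Against: the diene terminus C10 is 1,1-disubstituted and the dienophile carbon C4 is fully substituted, so two congested bonds must form next to each other. The endo/exo preference has to deliver a trans A/B fusion. The C8 quaternary centre must be set earlier on a cyclohexane with no ring B to direct it. C20 arrives as a protected alcohol, the C1=C2 alkene has to be reduced, and the C12 and C16 carbonyls need unmasking.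
- Comparison: the chosen strategy sets C8 on a rigid ring B next to the C6 ester and fixes C9 and C10 through the tether, and C20 appears directly as the aldehyde together with the C12 ketone.

Alternative 2: Ring C is disconnected at C12–C13. In the forward direction a Lewis acid activates a C12 aldehyde, and the γ-carbon C13 of a cyclopentenylmethylsilane that will become ring D attacks it (Hosomi–Sakurai type), closing the bicyclo[3.2.1]octane and giving the 16-methylene alcohol A2.
- For: the bridged ring and the exocyclic alkene form together under mild Lewis acid conditions, without a separate enol ether. For the ring C/D finish this is as good as or better than the gold step of the chosen route.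
- Against: the hard part, the C9–C11 bond and the C10 quaternary carbon bearing C20, must already be in place before the key step. C12 arrives as an alcohol and C20 as a silyl ether, so two oxidations follow, and a spiro ring D with its allylsilane has to be built on C8 first.
- Comparison: the chosen strategy spends its key step on C9–C11 and C10–C20 and reaches both carbonyls at the correct oxidation level.

Alternative 3: Ring B is disconnected at C6–C8 through a nine-membered C13–O–C7 lactone. In the forward direction its silyl ketene acetal rearranges [3,3] (Ireland–Claisen ring contraction), C6 bonds to C8, and the C7 acid is freed in A3.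
- For: C8 and C6 are set by chirality transfer in one pericyclic step and the C7 carboxyl needs no protection. On stereospecific formation of the C8 quaternary centre this is stronger than the substrate-controlled alkylation used here.
- Against: a nine-membered lactone has to be closed first. The chair or boat preference inside a medium ring is uncertain, so the C6/C8 configuration is uncertain too. The alkene ends at C13=C14, so C13 still has to be turned into the sp3 bridgehead, and rings C and A need many protecting groups.
- Comparison: the chosen route reaches C8 by two alkylations on a small, rigid enone and keeps the protecting groups to one ketal.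

Key step: step 15

## Route

Step 1
Reactants: 1 methyl (2E,4E)-hexa-2,4-dienoate (methyl sorbate); 2 tert-butyl 2-bromoacetate
Product: 3 4-tert-butyl 1-methyl 2-[(1E)-buta-1,3-dien-1-yl]butanedioate (racemic)
Conditions: LiN(i-Pr)2, THF/DMPU, −78 °C; then 2, −78 → −40 °C
Reagents that add atoms: none
Why: Deconjugative α-alkylation of the extended enolate of a sorbate ester: the bromoacetate attacks the α-carbon (C6), forming C6–C8 and leaving the E-configured 1-substituted butadiene C5=C10–C1=C2; C6 forms racemic and is corrected in step 6.

Step 2
Reactants: 3 diene diester from step 1; 4 2-methylprop-2-enal (methacrolein)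
Product: 5 4-tert-butyl 1-methyl 2-[(1R,6R)-6-formyl-6-methylcyclohex-2-en-1-yl]butanedioate (both C6 epimers)
Conditions: (R)-1-(2-methylphenyl)-3,3-diphenyltetrahydro-1H,3H-pyrrolo[1,2-c][1,3,2]oxazaborole·HN(SO2CF3)2 (20 mol%), CH2Cl2, −78 → −40 °C
Reagents that add atoms: none
Why: Catalytic asymmetric Diels–Alder reaction of a 2-substituted acrolein bound to a chiral oxazaborolidinium Lewis acid; the 1-substituted diene reacts "ortho" (C4–C5 and C3–C2) and endo to the formyl group, which places CHO (later C19) cis to the C6 chain, and the catalyst selects the dienophile face and so sets C4 and C5. The remote C6 centre carries two similar groups and should not bias the diene face, so both C6 epimers are expected.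

Step 3
Reactants: 5 cyclohexene aldehyde
Product: 6 (1R,2R)-2-(4-tert-butoxy-1-methoxy-1,4-dioxobutan-2-yl)-1-methylcyclohex-3-ene-1-carboxylic acid (both C6 epimers)
Conditions: NaClO2, NaH2PO4, 2-methylbut-2-ene, t-BuOH/H2O, 0 °C → rt
Reagents that add atoms: sodium chlorite, [Na+].[O-]Cl=O
Why: Pinnick oxidation of a non-enolisable aldehyde; the alkene scavenger protects the ring alkene from hypochlorite and the esters are inert.

Step 4
Reactants: 6 cyclohexene carboxylic acid
Product: 7 4-tert-butyl 1-methyl 2-[(1R,6R)-6-(methoxycarbonyl)-6-methylcyclohex-2-en-1-yl]butanedioate (both C6 epimers)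
Conditions: MeI, K2CO3, DMF, rt
Reagents that add atoms: iodomethane, CI
Why: SN2 O-methylation of the carboxylate, which works at a hindered tertiary carboxyl where acid-catalysed esterification is slow and which spares the tert-butyl ester.

Step 5
Reactants: 7 triester
Product: 8 4-methoxy-3-[(1R,6R)-6-(methoxycarbonyl)-6-methylcyclohex-2-en-1-yl]-4-oxobutanoic acid (both C6 epimers)
Conditions: CF3CO2H, CH2Cl2, 0 °C → rt
Reagents that add atoms: none
Why: Acidolysis of the tert-butyl ester by loss of 2-methylpropene frees only the C9 carboxyl; the two methyl esters and the disubstituted alkene do not react under these conditions.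

Step 6
Reactants: 8 diester acid
Product: 11 dimethyl (3R,3aS,4R)-4-methyl-1-oxo-2,3,3a,4,5,6-hexahydro-1H-indene-3,4-dicarboxylate (ring A/B enone with 9-oxo and 1(10)-ene; H-5 β; 6β- and 4α-CO2Me), via acid chloride 9 (not isolated), via chloro ketone 10 (not isolated)
Conditions: (COCl)2, DMF (cat.), CH2Cl2, 0 °C → rt; SnCl4, CH2Cl2, −78 → −20 °C; aqueous work-up; NaOMe, MeOH, 0 °C → rt
Reagents that add atoms: none
Why: Intramolecular Friedel–Crafts-type acylation of an alkene: the C9 acylium attacks the nearer alkene carbon C10 (five-membered ring, cis fusion) in preference to C1, which would give a bridged bicyclo[3.3.1]nonane, and chloride caps C1. Methoxide then removes hydrogen chloride by E1cB to the conjugated 1(10)-enone and equilibrates C6 to the ester trans to C4, so both C6 epimers converge; C5 is not acidic in this enone and keeps its configuration.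

Step 7
Reactants: 11 ring A/B enone; 12 3-bromoprop-1-yne (propargyl bromide)
Product: 13 dimethyl 4-methyl-1-oxo-2-(prop-2-yn-1-yl)-2,3,3a,4,5,6-hexahydro-1H-indene-3,4-dicarboxylate (propargyl mainly 8α, trans to the 6β-ester)
Conditions: LiN(i-Pr)2, THF, −78 °C; then 12, −78 → −30 °C
Reagents that add atoms: none
Why: Kinetic α′-deprotonation of a cross-conjugated enone can occur only at C8, because C10 is sp2, and the enolate is alkylated by the reactive propargylic bromide; the C8 configuration is of no consequence because C8 becomes planar in step 8.

Step 8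
Reactants: 13 8-propargyl enone
Product: 14 trimethylsilyl dienol ether of 13 (8(9)-ene and 1(10)-ene, 9-OSiMe3)
Conditions: LiN(i-Pr)2, THF, −78 °C; then Me3SiCl, Et3N, −78 → 0 °C
Reagents that add atoms: chlorotrimethylsilane, C[Si](C)(C)Cl
Why: Kinetic α′-deprotonation again takes the C8 hydrogen (α to the ketone, faster than the γ-hydrogens at C2 or the hindered ester α-hydrogen at C6) and O-silylation fixes the C8=C9 enol regiochemistry; the alkyne C–H is less acidic than the ketone α-hydrogen, so any acetylide should pass its charge to the ketone before the silyl chloride is added.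

Step 9
Reactants: 14 silyl dienol ether; 15 but-3-en-2-one (methyl vinyl ketone)
Product: 16 dimethyl 4-methyl-1-oxo-2-(3-oxobutyl)-2-(prop-2-yn-1-yl)-2,3,3a,4,5,6-hexahydro-1H-indene-3,4-dicarboxylate (8β-propargyl, 8α-(3-oxobutyl))
Conditions: TiCl4, CH2Cl2, −78 °C; aq. NaHCO3
Reagents that add atoms: none
Why: Mukaiyama–Michael addition of the silyl enol ether to the Lewis-acid-activated enone forms the C8–C14 bond and the C8 quaternary centre without the polymerisation that lithium enolates cause with 15. The enone enters anti to the adjacent 6β-ester, so the chain is α and the propargyl group β; the dienyl silyl ether is held s-trans and cannot act as a Diels–Alder diene.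

Step 10
Reactants: 16 diketone
Product: 17 dimethyl 4-methyl-2-[2-(2-methyl-1,3-dioxolan-2-yl)ethyl]-1-oxo-2-(prop-2-yn-1-yl)-2,3,3a,4,5,6-hexahydro-1H-indene-3,4-dicarboxylate (12-ethylene ketal of 16)
Conditions: Me3SiOCH2CH2OSiMe3, Me3SiOSO2CF3 (cat.), CH2Cl2, −78 → −20 °C
Reagents that add atoms: 1,2-bis(trimethylsilyloxy)ethane, C[Si](C)(C)OCCO[Si](C)(C)C
Why: Silyl-triflate-catalysed ketalisation under aprotic conditions takes the unhindered saturated methyl ketone and leaves the C9 ketone, which is deactivated by conjugation and flanked by quaternary C8; the low temperature avoids acid-catalysed aldol closure of the 1,5-diketone.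

Step 11
Reactants: 17 ketal enone
Product: 19 dimethyl 4-methyl-2-[2-(2-methyl-1,3-dioxolan-2-yl)ethyl]-2-(prop-2-yn-1-yl)-3,3a,4,5,6,7-hexahydro-2H-indene-3,4-dicarboxylate (9(10)-ene), via tosylhydrazone 18 (not isolated)
Conditions: TsNHNH2, EtOH, 60 °C; then catecholborane, CHCl3, 0 °C; NaOAc·3H2O, 60 °C
Reagents that add atoms: none
Why: Reductive 1,3-transposition of an enone through its tosylhydrazone: hydride adds to C9, sulfinate leaves, and the allylic diazene loses N2 by a retro-ene shift that delivers hydrogen to C1 and moves the alkene to C9=C10. The mechanism allows no other regiochemistry and creates no stereocentre; catecholborane does not hydroborate the alkyne at this temperature.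

Step 12
Reactants: 19 ketal alkene
Product: 20 dimethyl 4-methyl-2-(3-oxobutyl)-2-(prop-2-yn-1-yl)-3,3a,4,5,6,7-hexahydro-2H-indene-3,4-dicarboxylate (9(10)-ene methyl ketone)
Conditions: pyridinium p-toluenesulfonate, acetone/H2O, 50 °C
Reagents that add atoms: water, O
Why: Mild acid hydrolysis of the dioxolane; the weak acid should not protonate the trisubstituted C9=C10 alkene, so the double bond stays in place.

Step 13
Reactants: 20 methyl ketone
Product: 21 dimethyl 2-[(4Z)-5-hydroxy-3-oxopent-4-en-1-yl]-4-methyl-2-(prop-2-yn-1-yl)-3,3a,4,5,6,7-hexahydro-2H-indene-3,4-dicarboxylate (hydroxymethylene ketone, Z-enol)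
Conditions: LiN(SiMe3)2, THF, −78 °C; HCO2CH2CF3, −78 → 0 °C; 1 M HCl
Reagents that add atoms: 2,2,2-trifluoroethyl formate, O=COCC(F)(F)F
Why: Claisen-type formylation of the kinetic enolate: the silylamide removes a methyl hydrogen (C11) faster than a C13 hydrogen, and the activated formate traps the enolate at −78 °C before it equilibrates, which secures the C11–C20 regiochemistry; the hindered C6 ester hydrogen and the alkyne C–H are not competitive.

Step 14
Reactants: 21 hydroxymethylene ketone; 22 2,2-dimethylpropanoyl chloride (pivaloyl chloride)
Product: 23 dimethyl 2-[(4E)-5-(2,2-dimethylpropanoyloxy)-3-oxopent-4-en-1-yl]-4-methyl-2-(prop-2-yn-1-yl)-3,3a,4,5,6,7-hexahydro-2H-indene-3,4-dicarboxylate (ring A/B hydrindene (E)-β-pivaloyloxy enone, the photosubstrate)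
Conditions: 22, Et3N, DMAP (cat.), CH2Cl2, 0 °C
Reagents that add atoms: none
Why: O-Acylation of the hydroxymethylene ketone at the less hindered formyl oxygen gives the vinylogous anhydride; reversible conjugate addition of the amine catalyst should settle the double bond as the E isomer, and the bulky acyl group makes the enol ester stable enough to handle. The geometry is not critical for step 15.

Step 15
Reactants: 23 (E)-β-pivaloyloxy enone
Product: 24 cyclobutane photoadduct (rings A, B and C plus the C9–C11–C20–C10 cyclobutane; 12-oxo, 20-pivaloyloxy, 8β-propargyl, dimethyl 7,19-dioate)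
Conditions: hν (350 nm, Pyrex), degassed MeCN (0.005 M), rt
Reagents that add atoms: none
Why: Excitation of the β-acyloxy enone and intersystem crossing give a triplet that is twisted about C11=C20, so the geometry of 23 does not matter; C11 bonds to C9 in a 6-exo-trig closure (ring C) and leaves a 1,4-biradical with a tertiary radical at C10 and an acyloxy-stabilised radical at C20, which couples after spin inversion to close the four-membered ring through C10–C20. The closest known reaction type is the intramolecular de Mayo [2+2] photocycloaddition of enol esters of 1,3-dicarbonyl compounds with alkenes held by a three-atom link between the carbonyl carbon and the alkene, which gives the straight bicyclo[4.2.0]octanone. C9 is set by the tether, which leaves C8 through C14 on the α face so that C11 can reach only the α lobe of C9 (cis B/C fusion, H-9 β). C10 is set by ring strain, because a cyclobutane can only be cis-fused to the five-membered ring, so C20 also arrives α, cis to C19 and trans to H-5. C11 follows from the cis fusion of ring C with the cyclobutane, and C20 should carry the pivalate on the convex face, anti to C12; both centres are erased in step 18. The step needs chemoselectivity for the alkene over the alkyne, the straight regiochemistry and α-face attack: the alkyne or the crossed mode would demand a seven- or eight-membered first closure, and the face is imposed by the tether. The C12 carbonyl has no γ-hydrogen to abstract on its alkyl side, because C8 is quaternary.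

Step 16
Reactants: 24 cyclobutane photoadduct
Product: 25 tert-butyldimethylsilyl enol ether of 24 (12(13)-ene, 12-OSi)
Conditions: LiN(SiMe3)2, THF, −78 °C; then t-BuMe2SiOSO2CF3
Reagents that add atoms: tert-butyldimethylsilyl trifluoromethanesulfonate, CC(C)(C)[Si](C)(C)OS(=O)(=O)C(F)(F)F
Why: Kinetic enolisation of the C12 ketone occurs at the C13 methylene and not at C11, a hindered cyclobutane methine whose deprotonation would also strain the ring; O-silylation fixes this regiochemistry. The hindered pivalate is not attacked by the silylamide at −78 °C.

Step 17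
Reactants: 25 silyl enol ether
Product: 26 tetracyclic 12-ketone with ring D closed, 16-methylene and the pivaloyloxy cyclobutane (dimethyl 7,19-dioate)
Conditions: Ph3PAuNTf2 (5 mol%), CH2Cl2/H2O (10:1), rt → 40 °C
Reagents that add atoms: none
Why: Gold-catalysed Conia-ene-type carbocyclisation of a silyl enol ether onto a terminal alkyne: C13 adds anti to the gold-activated C16 in a 5-exo-dig closure, and protodeauration gives the exocyclic methylene while the silyl group is lost to water. C13 can only form with the bridge on the face of the propargyl group, so its configuration follows from C8.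

Step 18
Reactants: 26 pivaloyloxy cyclobutane
Product: 28 dimethyl 12,20-dioxogibberell-16-ene-7,19-dioate (12-ketone and C20 aldehyde), via cyclobutanol 27 (not isolated)
Conditions: NaOMe (0.5 equiv), MeOH, 0 °C → rt
Reagents that add atoms: none
Why: Methanolysis of the pivalate gives the cyclobutanol alkoxide, which undergoes strain-driven retro-aldol cleavage of C11–C20 to the C20 aldehyde and the C12 enolate, protonated at C11. Methoxide is used because carbonate cleaves pivalates too slowly; C10 is quaternary, C13 is a bridgehead and C6 already has its stable configuration, so nothing epimerises.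

Step 19
Reactants: 28 keto aldehyde dimethyl ester
Product: 29 12,20-dioxogibberell-16-ene-7,19-dioic acid (the target; 4α- and 6β-carboxyl, 10α-formyl, H-5 β, H-9 β, β-oriented C15–C16 bridge)
Conditions: n-PrSLi (from n-PrSH, n-BuLi), HMPA, rt; then 1 M HCl
Reagents that add atoms: none
Why: SN2 demethylation of both methyl esters by thiolate at the methyl carbon, which works at the hindered C7 and tertiary C19 esters where saponification fails; addition of thiolate to the aldehyde is reversible and is undone on acidic work-up.

## Compound list

1 | methyl (2E,4E)-hexa-2,4-dienoate (methyl sorbate) | C/C=C/C=C/C(=O)OC | starting material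
2 | tert-butyl 2-bromoacetate | CC(C)(C)OC(=O)CBr | starting material
3 | 4-tert-butyl 1-methyl 2-[(1E)-buta-1,3-dien-1-yl]butanedioate (racemic) | C=C/C=C/C(CC(=O)OC(C)(C)C)C(=O)OC | intermediate
4 | 2-methylprop-2-enal (methacrolein) | CC(=C)C=O | starting material
5 | 4-tert-butyl 1-methyl 2-[(1R,6R)-6-formyl-6-methylcyclohex-2-en-1-yl]butanedioate (C6 epimers) | COC(=O)C(CC(=O)OC(C)(C)C)[C@H]1C=CCC[C@@]1(C)C=O | intermediate
6 | (1R,2R)-2-(4-tert-butoxy-1-methoxy-1,4-dioxobutan-2-yl)-1-methylcyclohex-3-ene-1-carboxylic acid (C6 epimers) | COC(=O)C(CC(=O)OC(C)(C)C)[C@H]1C=CCC[C@@]1(C)C(=O)O | intermediate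
7 | 4-tert-butyl 1-methyl 2-[(1R,6R)-6-(methoxycarbonyl)-6-methylcyclohex-2-en-1-yl]butanedioate (C6 epimers) | COC(=O)C(CC(=O)OC(C)(C)C)[C@H]1C=CCC[C@@]1(C)C(=O)OC | intermediate
8 | 4-methoxy-3-[(1R,6R)-6-(methoxycarbonyl)-6-methylcyclohex-2-en-1-yl]-4-oxobutanoic acid (C6 epimers) | COC(=O)C(CC(=O)O)[C@H]1C=CCC[C@@]1(C)C(=O)OC | intermediate
9 | acid chloride of 8: methyl 4-chloro-2-[(1R,6R)-6-(methoxycarbonyl)-6-methylcyclohex-2-en-1-yl]-4-oxobutanoate | COC(=O)C(CC(=O)Cl)[C@H]1C=CCC[C@@]1(C)C(=O)OC | intermediate
10 | dimethyl 7-chloro-4-methyl-1-oxooctahydro-1H-indene-3,4-dicarboxylate (cis ring fusion, H-5 and H-10 β; mixture at C1 and C6) | O=C1CC(C(=O)OC)[C@H]2[C@@H]1C(Cl)CC[C@@]2(C)C(=O)OC | intermediate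
11 | dimethyl (3R,3aS,4R)-4-methyl-1-oxo-2,3,3a,4,5,6-hexahydro-1H-indene-3,4-dicarboxylate (9-oxo, 1(10)-ene, H-5 β, 6β- and 4α-CO2Me) | O=C1C[C@@H](C(=O)OC)[C@H]2C1=CCC[C@@]2(C)C(=O)OC | intermediate
12 | 3-bromoprop-1-yne (propargyl bromide) | C#CCBr | starting material
13 | dimethyl 4-methyl-1-oxo-2-(prop-2-yn-1-yl)-2,3,3a,4,5,6-hexahydro-1H-indene-3,4-dicarboxylate (major epimer drawn: propargyl 8α, trans to the 6β-ester) | O=C1[C@H](CC#C)[C@@H](C(=O)OC)[C@H]2C1=CCC[C@@]2(C)C(=O)OC | intermediate
14 | trimethylsilyl dienol ether of 13 (8(9)-ene, 1(10)-ene, 9-OSiMe3) | C[Si](C)(C)OC1=C(CC#C)[C@@H](C(=O)OC)[C@H]2C1=CCC[C@@]2(C)C(=O)OC | intermediate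
15 | but-3-en-2-one (methyl vinyl ketone) | CC(=O)C=C | starting material
16 | dimethyl 4-methyl-1-oxo-2-(3-oxobutyl)-2-(prop-2-yn-1-yl)-2,3,3a,4,5,6-hexahydro-1H-indene-3,4-dicarboxylate (9-oxo-1(10)-ene; 8β-propargyl, 8α-(3-oxobutyl)) | C#CC[C@]1(CCC(C)=O)C(=O)C2=CCC[C@@](C)(C(=O)OC)[C@H]2[C@@H]1C(=O)OC | intermediate
17 | 12-ethylene ketal of 16 | C#CC[C@]1(CCC2(C)OCCO2)C(=O)C3=CCC[C@@](C)(C(=O)OC)[C@H]3[C@@H]1C(=O)OC | intermediate
18 | 9-(4-methylbenzenesulfonyl)hydrazone of 17 | C#CC[C@]1(CCC2(C)OCCO2)C(=NNS(=O)(=O)c3ccc(C)cc3)C4=CCC[C@@](C)(C(=O)OC)[C@H]4[C@@H]1C(=O)OC | intermediate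
19 | dimethyl 4-methyl-2-[2-(2-methyl-1,3-dioxolan-2-yl)ethyl]-2-(prop-2-yn-1-yl)-3,3a,4,5,6,7-hexahydro-2H-indene-3,4-dicarboxylate (9(10)-ene, 8β-propargyl) | C#CC[C@]1(CCC2(C)OCCO2)C=C3CCC[C@@](C)(C(=O)OC)[C@H]3[C@@H]1C(=O)OC | intermediate
20 | dimethyl 4-methyl-2-(3-oxobutyl)-2-(prop-2-yn-1-yl)-3,3a,4,5,6,7-hexahydro-2H-indene-3,4-dicarboxylate (9(10)-ene; 8β-propargyl, 8α-(3-oxobutyl)) | C#CC[C@]1(CCC(C)=O)C=C2CCC[C@@](C)(C(=O)OC)[C@H]2[C@@H]1C(=O)OC | intermediate
21 | dimethyl 2-[(4Z)-5-hydroxy-3-oxopent-4-en-1-yl]-4-methyl-2-(prop-2-yn-1-yl)-3,3a,4,5,6,7-hexahydro-2H-indene-3,4-dicarboxylate (hydroxymethylene ketone, Z-enol) | C#CC[C@]1(CCC(=O)/C=C\O)C=C2CCC[C@@](C)(C(=O)OC)[C@H]2[C@@H]1C(=O)OC | intermediate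
22 | 2,2-dimethylpropanoyl chloride (pivaloyl chloride) | CC(C)(C)C(=O)Cl | starting material
23 | dimethyl 2-[(4E)-5-(2,2-dimethylpropanoyloxy)-3-oxopent-4-en-1-yl]-4-methyl-2-(prop-2-yn-1-yl)-3,3a,4,5,6,7-hexahydro-2H-indene-3,4-dicarboxylate (ring A/B hydrindene (E)-β-pivaloyloxy enone) | C#CC[C@]1(CCC(=O)/C=C/OC(=O)C(C)(C)C)C=C2CCC[C@@](C)(C(=O)OC)[C@H]2[C@@H]1C(=O)OC | intermediate
24 | cyclobutane photoadduct with C20 pivalate (rings A, B, C and the C9–C11–C20–C10 cyclobutane; 12-oxo, 8β-propargyl) | C#CC[C@@]12CCC(=O)[C@H]3[C@H](OC(=O)C(C)(C)C)[C@]4(CCC[C@@](C)(C(=O)OC)[C@H]4[C@@H]1C(=O)OC)[C@@H]23 | intermediate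
25 | 12(13)-ene tert-butyldimethylsilyl enol ether of 24 | C#CC[C@@]12CC=C(O[Si](C)(C)C(C)(C)C)[C@H]3[C@H](OC(=O)C(C)(C)C)[C@]4(CCC[C@@](C)(C(=O)OC)[C@H]4[C@@H]1C(=O)OC)[C@@H]23 | intermediate
26 | ring D closed 12-ketone with 16-methylene and pivaloyloxy cyclobutane | C=C1C[C@]23C[C@H]1C(=O)[C@H]4[C@H](OC(=O)C(C)(C)C)[C@]5(CCC[C@@](C)(C(=O)OC)[C@H]5[C@@H]3C(=O)OC)[C@@H]24 | intermediate
27 | cyclobutanol from 26 | C=C1C[C@]23C[C@H]1C(=O)[C@H]4[C@H](O)[C@]5(CCC[C@@](C)(C(=O)OC)[C@H]5[C@@H]3C(=O)OC)[C@@H]24 | intermediate
28 | dimethyl 12,20-dioxogibberell-16-ene-7,19-dioate | C=C1C[C@]23C[C@H]1C(=O)C[C@H]2[C@]1(C=O)CCC[C@@](C)(C(=O)OC)[C@H]1[C@@H]3C(=O)OC | intermediate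
29 | 12,20-dioxogibberell-16-ene-7,19-dioic acid | C=C1C[C@]23C[C@H]1C(=O)C[C@H]2[C@]1(C=O)CCC[C@@](C)(C(=O)O)[C@H]1[C@@H]3C(=O)O | target

## Step count and least certain steps

Total step count: 19. Longest linear sequence: 19 steps (1 to 29; the route is fully linear).

**Step 15 (key step).** The likely failure is energy wasting: the acyclic enone triplet can relax by rotation about C11=C20 faster than it closes the six-membered ring, and a light-induced 1,3-acyl shift of the enol ester can compete. Fallback: irradiate the free hydroxymethylene ketone 21 instead (300 nm, MeCN). Its hydrogen-bonded cis-enol cannot relax by rotation, which is the classical de Mayo arrangement. The cyclobutanol F1 would open in the flask by retro-aldol to the keto aldehyde F2. Treatment of F2 with t-BuMe2SiOSO2CF3 and Et3N should give mainly the 12(13)-ene silyl enol ether F3, since C11 is shielded by C9 and its two quaternary neighbours. Ph3PAuNTf2 in wet CH2Cl2 would then close ring D, and the fallback rejoins the route at 28. Its weakness is the less secure C13/C11 enolisation, which the cyclobutane enforces in the main route.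

**Step 6.** The acylium may close on C1 to a bridged ketone, be captured by the neighbouring C7 ester, or the C1 cation may rearrange. Fallback from 8: make the S-ethyl thioester F4 (EtSH, N,N′-dicyclohexylcarbodiimide, DMAP), reduce it to the aldehyde F5 (Fukuyama reduction, Et3SiH, Pd/C), and close ring B by a Me2AlCl-promoted carbonyl-ene reaction. A concerted ene reaction cannot bond at C1 without a bridgehead alkene, so it should give the cis-fused homoallylic alcohol F6. Dess–Martin oxidation gives the β,γ-unsaturated ketone F7, and NaOMe in MeOH moves the alkene into conjugation and equilibrates C6, returning to 11.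

**Step 9.** Bond formation at the fully substituted, congested enol carbon may be slow, and loss of the silyl group or a second addition may compete. Fallback from 13: form the lithium enolate (LiN(i-Pr)2, THF, −78 °C) and add it to 3-(trimethylsilyl)but-3-en-2-one, whose α-silyl group stabilises the adduct anion and prevents polymerisation, to give the silyl diketone F8. KF in MeOH removes the silyl group and returns to 16.

**Step 11.** Hydrazone formation at the hindered, conjugated C9 ketone may be slow, and acid added to speed it may open the ketal. Fallback from 17: conjugate reduction with LiBH(s-Bu)3 and trapping of the C9 enolate with N-(5-chloropyridin-2-yl)bis(trifluoromethanesulfonyl)imide gives the enol triflate F9, which can only have the C9=C10 double bond. Reduction with Pd(OAc)2, PPh3, HCO2H and n-Bu3N at room temperature then gives 19; hydride transfer from formate should be fast enough that coupling of the terminal alkyne with the triflate does not compete.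

**Step 13.** Enolate equilibration before trapping would send the formyl group to C13, and the product is acidic enough to quench unreacted enolate. Fallback from 20: condense with tert-butoxybis(dimethylamino)methane in toluene at 80 °C, which attacks the methyl group under neutral conditions and gives the enaminone F10. Mild aqueous acid hydrolyses it to 21.

## Further compounds

F1 | step 15 | cyclobutanol photoadduct from 21 (not isolated) | C#CC[C@@]12CCC(=O)[C@H]3C(O)[C@]4(CCC[C@@](C)(C(=O)OC)[C@H]4[C@@H]1C(=O)OC)[C@@H]23
F2 | step 15 | ring A/B/C keto aldehyde with 8β-propargyl (12-ketone, C20 aldehyde) | C#CC[C@]12CCC(=O)C[C@H]1[C@]3(C=O)CCC[C@@](C)(C(=O)OC)[C@H]3[C@@H]2C(=O)OC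
F3 | step 15 | 12(13)-ene tert-butyldimethylsilyl enol ether of F2 | C#CC[C@]12CC=C(O[Si](C)(C)C(C)(C)C)C[C@H]1[C@]3(C=O)CCC[C@@](C)(C(=O)OC)[C@H]3[C@@H]2C(=O)OC
F4 | step 6 | S-ethyl thioester of 8 | CCSC(=O)CC(C(=O)OC)[C@H]1C=CCC[C@@]1(C)C(=O)OC
F5 | step 6 | C9 aldehyde from F4 | O=CCC(C(=O)OC)[C@H]1C=CCC[C@@]1(C)C(=O)OC
F6 | step 6 | cis-fused 9-hydroxy-1(2)-ene hydrindene diester | OC1CC(C(=O)OC)[C@H]2[C@@H]1C=CC[C@@]2(C)C(=O)OC
F7 | step 6 | cis-fused 9-oxo-1(2)-ene hydrindene diester | O=C1CC(C(=O)OC)[C@H]2[C@@H]1C=CC[C@@]2(C)C(=O)OC
F8 | step 9 | 13-trimethylsilyl derivative of 16 | C#CC[C@]1(CC([Si](C)(C)C)C(C)=O)C(=O)C2=CCC[C@@](C)(C(=O)OC)[C@H]2[C@@H]1C(=O)OC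
F9 | step 11 | C9 enol triflate (9(10)-ene) of the ketal series | C#CC[C@]1(CCC2(C)OCCO2)C(OS(=O)(=O)C(F)(F)F)=C3CCC[C@@](C)(C(=O)OC)[C@H]3[C@@H]1C(=O)OC
F10 | step 13 | (E)-β-dimethylamino enone from 20 | C#CC[C@]1(CCC(=O)/C=C/N(C)C)C=C2CCC[C@@](C)(C(=O)OC)[C@H]2[C@@H]1C(=O)OC
A1 | alternative 1 | ring A/B/C Diels–Alder adduct with 1(2)-ene, 12-ketal, C20 silyl ether and C16 dimethyl acetal | COC(OC)C[C@]23CCC4(OCCO4)C[C@H]2[C@]1(CO[Si](C)(C)C(C)(C)C)C=CC[C@@](C)(C(=O)OC)[C@H]1[C@@H]3C(=O)OC
A2 | alternative 2 | tetracyclic 12-alcohol with 16-methylene and C20 silyl ether | C=C1C[C@]23C[C@H]1[C@@H](O)C[C@H]2[C@]1(CO[Si](C)(C)C(C)(C)C)CCC[C@@](C)(C(=O)OC)[C@H]1[C@@H]3C(=O)OC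
A3 | alternative 3 | ring A/B/C 7-acid with 13(14)-ene, 12-ketal and silylated propargyl group | C[Si](C)(C)C#CC[C@]23C=CC4(OCCO4)C[C@H]2[C@]1(CO[Si](C)(C)C(C)(C)C)CCC[C@@](C)(C(=O)OC)[C@H]1[C@@H]3C(=O)O
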